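The ent-labdane target is cut at C3–C4 of ring A. Verbenone already holds ring B (C5–C10) with the C10 methyl, and its gem-dimethyl carbon is C4; the one bond it has in surplus is the cyclobutane bond C4–C7. In the key step a silyl Lewis acid breaks this bond in a verbenone-derived pinanone: C4 becomes a tertiary cation, C7–C8 a silyl enol ether, and an allylsilane on C10 traps C4, so that ring A and the trans-decalin arise in one operation with the C8 oxygen left where the 7-ene is needed. The precursor is a 6,6-dimethylbicyclo[3.1.1]heptan-2-one with methyl and 2-(trimethylsilylmethyl)allyl on C10 and the silyl-protected C11–C15 chain on C9.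

Key step: step 8

Remark: labdane numbering is used from compound 9 on, "ent-labdane" denotes only the ring configuration of the target (5R,10R, trans-fused), metal enolates and ion pairs are transient species without numbers, and the enolate alkylation of step 7 is assumed to occur on the face anti to the gem-dimethyl bridge, so the key-step precursor carries the C9 chain cis to the allyl arm and C9 is equilibrated after ring closure.

Step 1
Reactants: 1 dimethyl 3-methylpentanedioate (dimethyl 3-methylglutarate)
Product: 2 (R)-5-methoxy-3-methyl-5-oxopentanoic acid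
Conditions: pig liver esterase, 0.1 M NaH2PO4/Na2HPO4 buffer pH 7/MeOH 4:1, −10 °C, pH-stat with 1 M NaOH; then HCl to pH 2
Reagents that add atoms: water, O
Why: Enzymatic desymmetrisation of a prochiral diester (esterase hydrolysis of one of the two enantiotopic ester groups) should give the (R)-half-ester and so fixes the future C13 centre.

Step 2
Reactants: 2 (R)-5-methoxy-3-methyl-5-oxopentanoic acid
Product: 3 methyl (R)-5-hydroxy-3-methylpentanoate
Conditions: BH3·SMe2 (1.1 equiv), THF, −15 → 0 °C; MeOH quench; used at once
Reagents that add atoms: none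
Why: Chemoselective borane reduction of a carboxylic acid beside an ester (the acyloxyborane is reduced fast, the ester is left), with the stereocentre untouched.

Step 3
Reactants: 3 methyl (R)-5-hydroxy-3-methylpentanoate
Product: 4 methyl (R)-3-methyl-5-(triisopropylsilyloxy)pentanoate
Conditions: iPr3SiCl (1.2 equiv), imidazole (2.5 equiv), DMF, 23 °C
Reagents that add atoms: triisopropylsilyl chloride, CC(C)[Si](Cl)(C(C)C)C(C)C
Why: Silylation of a primary alcohol forestalls lactonisation of 3; the bulky triisopropylsilyl ether is chosen because it should survive the amide bases, the silyl Lewis acid of step 8 and the dissolving metal of step 12.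

Step 4
Reactants: 4 methyl (R)-3-methyl-5-(triisopropylsilyloxy)pentanoate
Product: 5 (S)-3-methyl-5-(triisopropylsilyloxy)pentan-1-ol
Conditions: LiAlH4 (1.0 equiv), Et2O, 0 °C; H2O, 15% NaOH, H2O
Reagents that add atoms: none
Why: Hydride reduction of an ester to the primary alcohol; the silyl ether is inert and the descriptor changes only through CIP priorities.

Step 5
Reactants: 5 (S)-3-methyl-5-(triisopropylsilyloxy)pentan-1-ol
Product: 6 (R)-(5-iodo-3-methylpentyloxy)triisopropylsilane
Conditions: I2 (1.2 equiv), PPh3 (1.2 equiv), imidazole (2.5 equiv), CH2Cl2, 0 → 23 °C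
Reagents that add atoms: iodine, II
Why: Appel-type iodination (SN2 displacement of the alkoxyphosphonium ion by iodide at a primary carbon), remote from the stereocentre.

Step 6
Reactants: 7 (1S,5S)-(−)-verbenone; 8 2-(trimethylsilylmethyl)allyltrimethylsilane
Product: 9 4,6,6-trimethyl-4-[2-(trimethylsilylmethyl)allyl]bicyclo[3.1.1]heptan-2-one (bridgeheads as in 7; allyl arm anti, methyl syn to the CMe2 bridge)
Conditions: TiCl4 (1.1 equiv), CH2Cl2, −78 °C, then 8 (1.3 equiv), −78 °C; Et3N/MeOH, then aqueous NaHCO3 at −78 °C
Reagents that add atoms: none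
Why: Hosomi–Sakurai conjugate allylation: the CH2= terminus of 8 adds to the β-carbon of the TiCl4-bound enone (labdane C10) from the face anti to the gem-dimethyl bridge, as organocopper reagents do with verbenone, and loss of one Me3Si group leaves a new, less nucleophilic allylsilane, which sets the quaternary C10 with C1 trans to C4.

Step 7
Reactants: 9 4,6,6-trimethyl-4-[2-(trimethylsilylmethyl)allyl]bicyclo[3.1.1]heptan-2-one; 6 (R)-(5-iodo-3-methylpentyloxy)triisopropylsilane
Product: 10 ketone 9 carrying on C3 of the pinanone (labdane C9) the (3S)-3-methyl-5-(triisopropylsilyloxy)pentyl chain, anti to the CMe2 bridge and cis to the allyl arm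
Conditions: LiN(iPr)2 (1.05 equiv), THF, −78 °C; then 6 (1.5 equiv), DMPU (4 equiv), −78 → 0 °C
Reagents that add atoms: none
Why: Alkylation of a lithium enolate that can form only toward C9 because C7 is a bridgehead; SN2 on the primary iodide from the face anti to the gem-dimethyl bridge (its syn methyl and the C10 methyl cover the other face) places the chain cis to the allyl arm, where it also screens the C8 carbonyl from that arm, and this centre is equilibrated in step 8.

Step 8
Reactants: 10 pinanone with methyl and 2-(trimethylsilylmethyl)allyl on C10 and the silyloxypentyl chain on C9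
Product: 13 2-methylene-15-(triisopropylsilyloxy)-17-nor-ent-labdan-8-one (trans-decalone; C9 chain equatorial and cis to the C10 methyl), via 9-epi silyl enol ether 11 (not isolated), via 9-epi decalone 12 (not isolated)
Conditions: Me3SiOTf (0.3 equiv), 2,6-di-tert-butyl-4-methylpyridine (0.1 equiv), CH2Cl2 (0.02 M), −40 → 0 °C; then NaOMe (0.5 equiv), MeOH, 0 → 23 °C
Reagents that add atoms: none
Why: Proposed new method: O-silylation of the C8 carbonyl gives a silyloxycarbenium ion, heterolysis of the strained adjacent C7–C4 bond then leaves the C7–C8 silyl enol ether and a tertiary cation at C4, the terminal CH2 of the C10 allylsilane adds to C4 (new bond C3–C4), and the β-silyl cation at C2 hands Me3Si+ back to triflate, so that the silyl group of 10 ends on the enol oxygen of 11 and the promoter turns over. The closest known reactions are the Lewis acid opening of nopinone- and verbanone-type cyclobutyl ketones to 2-propyl cations with enol derivatives, and the Lewis acid coupling of tertiary alkyl halides with allylsilanes (Sakurai-type termination of a cation). Ring A closes 6-endo with respect to the allylsilane double bond through a chair in which C1 on C10 and the cationic C4 on C5 are both equatorial on ring B, and the exocyclic methylene stays on C2. The C–C bond formation creates no stereocentre, the trans ring fusion following from the anti relation of C1 and C4 set in step 6; the methoxide finish cleaves 11 to 12 and equilibrates the only epimerisable centre, C9, through the C8–C9 enolate to the equatorial chain of 13, so that either C9 epimer of 10 would converge. The selectivity needed is capture of the C4 cation ahead of allylation of the activated carbonyl and ahead of proton loss: attack on C8 would need a bridged chair that folds the allyl arm under ring B against the C6 methylene and past the C9 chain on the same face, the carbonyl turns into an inert silyl enol ether at the moment the cation forms, a non-chelating silyl Lewis acid is used in substoichiometric amount, and the hindered pyridine removes the protic acid that would protodesilylate the allylsilane.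

Step 9
Reactants: 13 2-methylene-15-(triisopropylsilyloxy)-17-nor-ent-labdan-8-one
Product: 14 2-methylene-15-(triisopropylsilyloxy)-17-nor-ent-labd-7-en-8-yl trifluoromethanesulfonate
Conditions: KN(SiMe3)2 (1.1 equiv), THF, −78 °C; then PhNTf2 (1.2 equiv), −78 → 0 °C
Reagents that add atoms: N-phenylbis(trifluoromethanesulfonimide), O=S(=O)(N(c1ccccc1)S(=O)(=O)C(F)(F)F)C(F)(F)F
Why: Kinetic deprotonation by a bulky amide base at the unhindered C7 methylene, not at the tertiary C9–H beside the quaternary C10, followed by O-sulfonylation of the enolate (enol triflate formation), which fixes the alkene at C7–C8 and leaves C9 untouched.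

Step 10
Reactants: 14 2-methylene-15-(triisopropylsilyloxy)-17-nor-ent-labd-7-en-8-yl trifluoromethanesulfonate
Product: 15 2-oxo-15-(triisopropylsilyloxy)-17-nor-ent-labd-7-en-8-yl trifluoromethanesulfonate
Conditions: O3, CH2Cl2, −78 °C, Sudan Red 7B as end-point indicator; then PPh3 (1.5 equiv), −78 → 23 °C
Reagents that add atoms: ozone, [O-][O+]=O
Why: Ozonolysis of the electron-rich 1,1-disubstituted exocyclic alkene; the C7–C8 alkene is strongly deactivated toward electrophilic ozone by the triflyloxy group, which is why the cleavage is placed before the methyl coupling and not after it.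

Step 11
Reactants: 15 2-oxo-15-(triisopropylsilyloxy)-17-nor-ent-labd-7-en-8-yl trifluoromethanesulfonate
Product: 16 15-(triisopropylsilyloxy)-ent-labd-7-en-2-one
Conditions: Pd(PPh3)4 (5 mol%), SnMe4 (2 equiv), LiCl (3 equiv), DMF, 80 °C
Reagents that add atoms: tetramethyltin, C[Sn](C)(C)C
Why: Stille coupling of an alkenyl triflate (oxidative addition of zerovalent palladium into C–OTf, methyl transfer from tin, reductive elimination) under neutral conditions that tolerate the C2 ketone and the silyl ether and cannot move the alkene.

Step 12
Reactants: 16 15-(triisopropylsilyloxy)-ent-labd-7-en-2-one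
Product: 17 (2R)-15-(triisopropylsilyloxy)-ent-labd-7-en-2-ol (equatorial hydroxyl, trans to the C10 methyl)
Conditions: Li (4 equiv), NH3(l)/THF, EtOH (2 equiv), −78 °C; then NH4Cl
Reagents that add atoms: none
Why: Dissolving-metal reduction of a ketone under thermodynamic control should give the equatorial C2 alcohol, the epimer that avoids the two syn-axial methyl groups on C4 and C10 (a hydride would enter from the open face and give the axial alcohol); the isolated trisubstituted alkene and the silyl ether are inert.

Step 13
Reactants: 17 (2R)-15-(triisopropylsilyloxy)-ent-labd-7-en-2-ol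
Product: 18 (2R,5R,9R,10R,13S)-labd-7-ene-2,15-diol
Conditions: Bu4NF (1.5 equiv), THF, 0 → 23 °C
Reagents that add atoms: none
Why: Fluoride cleavage of the silyl ether, driven by the Si–F bond, frees the primary alcohol without touching the alkene or the secondary alcohol.

Step 14
Reactants: 18 (2R,5R,9R,10R,13S)-labd-7-ene-2,15-diol
Product: 19 (2R,5R,9R,10R,13S)-labd-7-ene-2,15-diyl diacetate (CNP0220683.1)
Conditions: Ac2O (4 equiv), pyridine, DMAP (0.1 equiv), CH2Cl2, 23 °C
Reagents that add atoms: acetic anhydride, CC(=O)OC(C)=O
Why: DMAP-catalysed acylation esterifies the primary and the unhindered equatorial secondary alcohol in one operation, with retention at C2.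

Compound list
1 | dimethyl 3-methylpentanedioate | COC(=O)CC(C)CC(=O)OC | starting material
2 | (R)-5-methoxy-3-methyl-5-oxopentanoic acid | COC(=O)C[C@H](C)CC(=O)O | intermediate
3 | methyl (R)-5-hydroxy-3-methylpentanoate | COC(=O)C[C@H](C)CCO | intermediate
4 | methyl (R)-3-methyl-5-(triisopropylsilyloxy)pentanoate | COC(=O)C[C@H](C)CCO[Si](C(C)C)(C(C)C)C(C)C | intermediate
5 | (S)-3-methyl-5-(triisopropylsilyloxy)pentan-1-ol | OCC[C@H](C)CCO[Si](C(C)C)(C(C)C)C(C)C | intermediate
6 | (R)-(5-iodo-3-methylpentyloxy)triisopropylsilane | ICC[C@H](C)CCO[Si](C(C)C)(C(C)C)C(C)C | intermediate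
7 | (1S,5S)-(−)-verbenone | CC1=CC(=O)[C@H]2C[C@@H]1C2(C)C | starting material
8 | 2-(trimethylsilylmethyl)allyltrimethylsilane | C=C(C[Si](C)(C)C)C[Si](C)(C)C | starting material
9 | 4,6,6-trimethyl-4-[2-(trimethylsilylmethyl)allyl]bicyclo[3.1.1]heptan-2-one, allyl arm anti to the CMe2 bridge | C1C(=O)[C@H]2C[C@H](C2(C)C)[C@@]1(C)CC(=C)C[Si](C)(C)C | intermediate
10 | ketone 9 with the (3S)-3-methyl-5-(triisopropylsilyloxy)pentyl chain on labdane C9, cis to the allyl arm | CC(C)[Si](C(C)C)(C(C)C)OCC[C@@H](C)CC[C@H]1C(=O)[C@H]2C[C@H](C2(C)C)[C@@]1(C)CC(=C)C[Si](C)(C)C | intermediate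
11 | 9-epi-2-methylene-15-(triisopropylsilyloxy)-8-(trimethylsilyloxy)-17-nor-ent-labd-7-ene | CC(C)[Si](C(C)C)(C(C)C)OCC[C@@H](C)CC[C@H]1C(O[Si](C)(C)C)=CC[C@@H]2C(C)(C)CC(=C)C[C@@]12C | intermediate
12 | 9-epi-2-methylene-15-(triisopropylsilyloxy)-17-nor-ent-labdan-8-one (C9 chain axial) | CC(C)[Si](C(C)C)(C(C)C)OCC[C@@H](C)CC[C@H]1C(=O)CC[C@@H]2C(C)(C)CC(=C)C[C@@]12C | intermediate
13 | 2-methylene-15-(triisopropylsilyloxy)-17-nor-ent-labdan-8-one (C9 chain equatorial) | CC(C)[Si](C(C)C)(C(C)C)OCC[C@@H](C)CC[C@@H]1C(=O)CC[C@@H]2C(C)(C)CC(=C)C[C@@]12C | intermediate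
14 | 2-methylene-15-(triisopropylsilyloxy)-17-nor-ent-labd-7-en-8-yl trifluoromethanesulfonate | CC(C)[Si](C(C)C)(C(C)C)OCC[C@@H](C)CC[C@@H]1C(OS(=O)(=O)C(F)(F)F)=CC[C@@H]2C(C)(C)CC(=C)C[C@@]12C | intermediate
15 | 2-oxo-15-(triisopropylsilyloxy)-17-nor-ent-labd-7-en-8-yl trifluoromethanesulfonate | CC(C)[Si](C(C)C)(C(C)C)OCC[C@@H](C)CC[C@@H]1C(OS(=O)(=O)C(F)(F)F)=CC[C@@H]2C(C)(C)CC(=O)C[C@@]12C | intermediate
16 | 15-(triisopropylsilyloxy)-ent-labd-7-en-2-one | CC(C)[Si](C(C)C)(C(C)C)OCC[C@@H](C)CC[C@@H]1C(C)=CC[C@@H]2C(C)(C)CC(=O)C[C@@]12C | intermediate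
17 | (2R)-15-(triisopropylsilyloxy)-ent-labd-7-en-2-ol | CC(C)[Si](C(C)C)(C(C)C)OCC[C@@H](C)CC[C@@H]1C(C)=CC[C@@H]2C(C)(C)C[C@@H](O)C[C@@]12C | intermediate
18 | (2R,5R,9R,10R,13S)-labd-7-ene-2,15-diol | OCC[C@@H](C)CC[C@@H]1C(C)=CC[C@@H]2C(C)(C)C[C@@H](O)C[C@@]12C | intermediate
19 | (2R,5R,9R,10R,13S)-labd-7-ene-2,15-diyl diacetate | CC(=O)OCC[C@@H](C)CC[C@@H]1C(C)=CC[C@@H]2C(C)(C)C[C@@H](OC(C)=O)C[C@@]12C | target

Total step count: 14. Longest linear sequence: 13 steps (steps 1–5 and 7–14, from 1).

Steps most likely to fail

For step 8, the silyl-activated carbonyl may be allylated by the tethered allylsilane before the four-membered ring ionises, the C4 cation may be lost by elimination or hydride shift before ring A closes, or the silyl transfer may fail to turn over. The fallback separates the two events into two reactions of known type; it sets out from 10 and comes back at 12. Compound 10 is opened with Me3SiI (1.2 equiv, CH2Cl2, −40 → 0 °C, a trace of the hindered pyridine), the iodide-assisted opening known for cyclopropyl ketones and for nopinone-type cyclobutyl ketones, which parks the cation as the tertiary iodide and masks the carbonyl, giving the ring-opened silyl enol ether iodide F1. F1 is then ionised with TiCl4 in CH2Cl2 at −78 °C, the standard coupling of a tertiary alkyl halide with an allylsilane, with the bulky C5 group and the trans allyl arm both pseudo-equatorial on ring B. Work-up with 1 M HCl gives 12, which the NaOMe/MeOH finish of step 8 converts to 13.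

For step 7, C-alkylation of the hindered enolate by an unactivated primary iodide may be slower than proton transfer, O-alkylation or dehydroiodination of 6. The fallback goes through the more nucleophilic aza-enolate; it sets out from 9 and 6 and comes back at 10. Compound 9 and Me2NNH2 (AcOH cat., EtOH, 60 °C) give the N,N-dimethylhydrazone F2. LiN(iPr)2 (THF, 0 °C) and then 6 (−78 → 0 °C) give the alkylated hydrazone F3, again only at C9 and anti to the bridge. Cu(OAc)2 in THF/H2O at 23 °C cleaves F3 to 10.

For step 6, TiCl4 may open the cyclobutane of the enone, or attack at the hindered β-carbon may be too slow. The fallback is an organocopper conjugate addition; it sets out from 7 and comes back at 9. Commercial 2-(chloromethyl)allyltrimethylsilane and Mg in THF give [2-(trimethylsilylmethyl)allyl]magnesium chloride F4. With CuBr·SMe2 and Me3SiCl (THF, −78 °C) F4 adds to 7 anti to the bridge to give the silyl enol ether F5, and K2CO3 in MeOH at 0 °C gives 9.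

Further compounds
F1 | step 8 | ring-opened cyclohexenyl trimethylsilyl ether of 10 with a 2-iodo-2-propyl group on C5 | CC(C)[Si](C(C)C)(C(C)C)OCC[C@@H](C)CC[C@H]1C(O[Si](C)(C)C)=CC[C@H](C(C)(C)I)[C@@]1(C)CC(=C)C[Si](C)(C)C
F2 | step 7 | N,N-dimethylhydrazone of 9 | C1C(=NN(C)C)[C@H]2C[C@H](C2(C)C)[C@@]1(C)CC(=C)C[Si](C)(C)C
F3 | step 7 | N,N-dimethylhydrazone of 10 | CC(C)[Si](C(C)C)(C(C)C)OCC[C@@H](C)CC[C@H]1C(=NN(C)C)[C@H]2C[C@H](C2(C)C)[C@@]1(C)CC(=C)C[Si](C)(C)C
F4 | step 6 | [2-(trimethylsilylmethyl)allyl]magnesium chloride | C=C(C[Si](C)(C)C)C[Mg]Cl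
F5 | step 6 | trimethylsilyl enol ether of 9 | C1=C(O[Si](C)(C)C)[C@H]2C[C@H](C2(C)C)[C@@]1(C)CC(=C)C[Si](C)(C)C
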